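**Plan**

Labels: ring B and ring C are the benzo rings of the two dihydrofurans; Ca/Cb (on ring B) and Ca'/Cb' (on ring C) are their C3 and C2 carbons.
Retrosynthesis cuts, in this order: the ring B–CH= bond of the seven-membered ring (Heck), the Ca–ring C bond (decarboxylative arylation), the ring B–Ca bond with return of that ring carbon to the carboxyl carbon (flavanone ring contraction), and in the second fragment the Ca'–Cb' bond (carbene C–H insertion).
Enabling feature: ring B carries two meta oxygens (one is the furan oxygen), a carbon substituent on the ring carbon next to the fusion, and the O–Cb(4-hydroxyphenyl)–Ca unit. This is ring A, O1, C2 and C3 of a 5,7-dioxygenated flavanone whose C4 has left the ring, so (S)-naringenin supplies ring B, the aryl group, the Cb configuration and, at O5, the handle for the alkene carbon.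
Forward: naringenin is protected and contracted to the ring-B dihydrofuran ester; ring C is built from 1-bromo-3,5-dimethoxybenzene and its dihydrofuran is closed by rhodium carbene insertion; the fragments are joined at Ca, the seven-membered ring is closed by a 7-endo Heck reaction, and the phenols are freed.
Stereochemistry: Cb is C2 of (S)-naringenin; Ca is set trans to it in the ring contraction and again in the radical arylation; Ca' comes from the chiral dirhodium catalyst and Cb' from acid equilibration to the trans isomer.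

Key step: step 4

Assumption: Rh2(R-PTAD)4 is written for whichever enantiomer of the dirhodium carboxylate gives (3R)-25; if its sense of induction on this substrate is the opposite, the S-configured catalyst is used.

**Route**

Step 1
Reactants: 1 (S)-naringenin
Product: 2 (S)-sakuranetin (7-O-methylnaringenin)
Conditions: MeOH (1.05 equiv), PPh3, DIAD, THF, 0 °C → rt
Reagents that add atoms: methanol, CO
Why: Mitsunobu etherification alkylates the most acidic phenol (7-OH, para to the carbonyl) under neutral conditions, so C2 is never exposed to base and cannot racemise by retro-oxa-Michael opening.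

Step 2
Reactants: 2 (S)-sakuranetin
Product: 3 (S)-7-O-methyl-4'-O-pivaloylnaringenin
Conditions: PivCl (1.1 equiv), pyridine, CH2Cl2, 0 °C
Reagents that add atoms: pivaloyl chloride, CC(C)(C)C(Cl)=O
Why: Acylation (ester formation) of the free 4'-phenol, while the 5-OH is hydrogen-bonded to the C4 carbonyl and stays untouched; the pivalate makes the 2-aryl group electron-poor for step 4.

Step 3
Reactants: 3 (S)-7-O-methyl-4'-O-pivaloylnaringenin
Product: 4 (S)-5-O-benzyl-7-O-methyl-4'-O-pivaloylnaringenin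
Conditions: BnOH, PPh3, DIAD, THF, 0 °C → rt
Reagents that add atoms: benzyl alcohol, OCc1ccccc1
Why: Mitsunobu etherification of the chelated 5-OH, a reaction known on 7,4'-di-O-acylnaringenins, avoids the carbonate/halide conditions under which 5-alkoxyflavanones open to chalcones and racemise.

Step 4
Reactants: 4 (S)-5-O-benzyl-7-O-methyl-4'-O-pivaloylnaringenin
Product: 6 methyl (2S,3S)-4-(benzyloxy)-6-methoxy-2-[4-(pivaloyloxy)phenyl]-2,3-dihydro-1-benzofuran-3-carboxylate, via enol ether 5 (not isolated)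
Conditions: PhI(OAc)2 (1.3 equiv), HC(OMe)3, conc. H2SO4 (cat.), rt
Reagents that add atoms: trimethyl orthoformate, COC(OC)OC
Why: Acid and orthoformate turn the ketone into enol ether 5, which attacks PhI(OAc)2 through C3 on the face anti to the 2-aryl group; methanol adds at C4, and as iodobenzene leaves the trivalent iodine centre the electron-rich ring-A carbon C4a shifts from C4 to C3 with inversion, the resulting dimethoxycarbenium ion collapsing to the methyl ester. The closest known reaction is the oxidative ring contraction of flavanones to trans-2-aryl-2,3-dihydrobenzofuran-3-carboxylates with PhI(OAc)2 or Tl(NO3)3 in trimethyl orthoformate, a 1,2-aryl shift of the semipinacol type. The five-membered ring O1–C2–C3–C4a–C8a closes by contraction of the pyranone: C4a bridges C4 and C3 in a phenonium-like three-membered transition state (3-exo-tet at C3) and ends bonded to C3 only. The new stereocentre Ca (old C3) is controlled by the C2 centre, since anti attack of iodine followed by inversion places the ester trans to the aryl group, which is also the more stable isomer; C2 is not touched and becomes Cb with S configuration. The step needs migration of C4a to win over migration of the 2-aryl group (isoflavone) and over dehydrogenation (flavone), and this is secured by the 5-benzyloxy and 7-methoxy groups, which make C4a electron-rich, together with the electron-poor 4-pivaloyloxyphenyl group. The acidic medium contains no base, so the flavanone cannot open to the chalcone and the configuration of naringenin is kept.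

Step 5
Reactants: 6 methyl (2S,3S)-4-(benzyloxy)-6-methoxy-2-[4-(pivaloyloxy)phenyl]-2,3-dihydro-1-benzofuran-3-carboxylate
Product: 7 (2S,3S)-4-(benzyloxy)-6-methoxy-2-[4-(pivaloyloxy)phenyl]-2,3-dihydro-1-benzofuran-3-carboxylic acid
Conditions: Me3SnOH, ClCH2CH2Cl, 80 °C; then 1 M HCl wash
Reagents that add atoms: trimethyltin hydroxide, C[Sn](C)(C)O
Why: Ester cleavage with trimethyltin hydroxide delivers hydroxide to the methyl ester under neutral conditions, which should spare the hindered aryl pivalate and avoid base-induced retro-oxa-Michael opening of the β-aryloxy ester.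

Step 6
Reactants: 7 (2S,3S)-4-(benzyloxy)-6-methoxy-2-[4-(pivaloyloxy)phenyl]-2,3-dihydro-1-benzofuran-3-carboxylic acid
Product: 8 (2S,3S)-4-hydroxy-6-methoxy-2-[4-(pivaloyloxy)phenyl]-2,3-dihydro-1-benzofuran-3-carboxylic acid
Conditions: H2 (1 atm), Pd/C (10 %), EtOAc, rt
Reagents that add atoms: none
Why: Hydrogenolysis of the aryl benzyl ether is done here, before any alkene is in the molecule, and the electron-poor 2-aryl group keeps the benzylic C2–O bond intact.

Step 7
Reactants: 8 (2S,3S)-4-hydroxy-6-methoxy-2-[4-(pivaloyloxy)phenyl]-2,3-dihydro-1-benzofuran-3-carboxylic acid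
Product: 10 (2S,3S)-4-(tert-butyldimethylsilyloxy)-6-methoxy-2-[4-(pivaloyloxy)phenyl]-2,3-dihydro-1-benzofuran-3-carboxylic acid, via silyl ester 9 (not isolated)
Conditions: TBSCl (2.5 equiv), imidazole, DMF, rt; then AcOH/THF/H2O, rt
Reagents that add atoms: tert-butyldimethylsilyl chloride, CC(C)(C)[Si](C)(C)Cl
Why: Silylation of phenol and acid followed by selective hydrolysis of the labile silyl ester leaves the phenol as a small silyl ether that tolerates the organozinc coupling and can later be turned into the triflate without acid.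

Step 8
Reactants: 11 1-bromo-3,5-dimethoxybenzene; 12 4-methoxybenzoyl chloride
Product: 14 (2-bromo-6-hydroxy-4-methoxyphenyl)(4-methoxyphenyl)methanone, via dimethoxy ketone 13 (not isolated)
Conditions: AlCl3, CH2Cl2, 0 °C → rt; then BCl3, 0 °C
Reagents that add atoms: none
Why: Friedel–Crafts acylation of 11 occurs para to one methoxy group at the position next to bromine, and BCl3 then cleaves only the methoxy group chelated to the new carbonyl (chelation-controlled ether cleavage), which fixes C–Br, C-acyl and C–OH on three neighbouring ring-C carbons.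

Step 9
Reactants: 14 (2-bromo-6-hydroxy-4-methoxyphenyl)(4-methoxyphenyl)methanone
Product: 16 3-bromo-5-methoxy-2-[1-(4-methoxyphenyl)ethenyl]phenol, via tertiary alcohol 15 (not isolated)
Conditions: MeMgBr (3.5 equiv), THF, 0 °C → rt; aq. NH4Cl; then TsOH·H2O (cat.), CH2Cl2, rt
Reagents that add atoms: methylmagnesium bromide, C[Mg]Br
Why: Grignard addition to the ketone of the magnesium phenoxide and acid-catalysed E1 dehydration of the tertiary diaryl carbinol should give the 1,1-diarylethylene needed for the Heck closure.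

Step 10
Reactants: 16 3-bromo-5-methoxy-2-[1-(4-methoxyphenyl)ethenyl]phenol
Product: 17 4-bromo-2-hydroxy-6-methoxy-3-[1-(4-methoxyphenyl)ethenyl]benzaldehyde
Conditions: MgCl2, Et3N, (CH2O)n, MeCN, reflux
Reagents that add atoms: paraformaldehyde (formaldehyde), C=O
Why: The magnesium-mediated ortho-formylation of phenols (Casnati–Skattebøl) is ortho-specific, and the only free ortho position of 16 is the carbon between OH and OMe, so the future C3a of ring C is functionalised without regioisomers.

Step 11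
Reactants: 17 4-bromo-2-hydroxy-6-methoxy-3-[1-(4-methoxyphenyl)ethenyl]benzaldehyde; 18 4-methoxybenzyl chloride
Product: 19 4-bromo-6-methoxy-2-[(4-methoxybenzyl)oxy]-3-[1-(4-methoxyphenyl)ethenyl]benzaldehyde
Conditions: K2CO3, NaI (cat.), DMF, 50 °C
Reagents that add atoms: none
Why: Williamson etherification installs the 4-methoxybenzyl group, whose CH2 becomes Cb' and whose aryl group becomes the 2-aryl substituent.

Step 12
Reactants: 19 4-bromo-6-methoxy-2-[(4-methoxybenzyl)oxy]-3-[1-(4-methoxyphenyl)ethenyl]benzaldehyde; 20 (3,5-dimethoxyphenyl)magnesium bromide (THF solution)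
Product: 21 rac-{4-bromo-6-methoxy-2-[(4-methoxybenzyl)oxy]-3-[1-(4-methoxyphenyl)ethenyl]phenyl}(3,5-dimethoxyphenyl)methanol
Conditions: THF, −40 → 0 °C
Reagents that add atoms: none
Why: Grignard addition to the aldehyde leaves the aryl bromide and the alkene untouched at low temperature, and the uncontrolled carbinol centre is removed in the next step.

Step 13
Reactants: 21 rac-{4-bromo-6-methoxy-2-[(4-methoxybenzyl)oxy]-3-[1-(4-methoxyphenyl)ethenyl]phenyl}(3,5-dimethoxyphenyl)methanol
Product: 22 {4-bromo-6-methoxy-2-[(4-methoxybenzyl)oxy]-3-[1-(4-methoxyphenyl)ethenyl]phenyl}(3,5-dimethoxyphenyl)methanone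
Conditions: activated MnO2, CH2Cl2, rt
Reagents that add atoms: none
Why: MnO2 oxidation of a doubly benzylic alcohol to the diaryl ketone is selective and leaves the alkene and ethers alone.

Step 14
Reactants: 22 {4-bromo-6-methoxy-2-[(4-methoxybenzyl)oxy]-3-[1-(4-methoxyphenyl)ethenyl]phenyl}(3,5-dimethoxyphenyl)methanone
Product: 23 hydrazone of 22 (E/Z mixture)
Conditions: N2H4·H2O (excess), AcOH (cat.), n-BuOH, 110 °C, under argon
Reagents that add atoms: hydrazine hydrate, NN
Why: Hydrazone condensation is forced with excess hydrazine and heat because the ketone has two ortho substituents, and it is the only carbonyl group in the molecule.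

Step 15
Reactants: 23 hydrazone of 22
Product: 25 (2S,3R)-6-bromo-3-(3,5-dimethoxyphenyl)-4-methoxy-2-(4-methoxyphenyl)-7-[1-(4-methoxyphenyl)ethenyl]-2,3-dihydro-1-benzofuran, via diazo compound 24 (not isolated)
Conditions: MnO2, CH2Cl2, rt, filtration; then Rh2(R-PTAD)4 (1 mol %), CH2Cl2, 0 °C, high dilution
Reagents that add atoms: none
Why: Oxidation of the hydrazone gives the diaryldiazomethane, and the chiral dirhodium carboxylate turns it into a donor/donor carbene that inserts into the activated benzylic C–H bond of the 4-methoxybenzyl ether (intramolecular 1,5 C–H insertion), which closes the dihydrofuran with catalyst-controlled configuration at C3 and the kinetic cis relationship at C2.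

Step 16
Reactants: 25 (2S,3R)-6-bromo-3-(3,5-dimethoxyphenyl)-4-methoxy-2-(4-methoxyphenyl)-7-[1-(4-methoxyphenyl)ethenyl]-2,3-dihydro-1-benzofuran
Product: 26 (2R,3R)-6-bromo-3-(3,5-dimethoxyphenyl)-4-methoxy-2-(4-methoxyphenyl)-7-[1-(4-methoxyphenyl)ethenyl]-2,3-dihydro-1-benzofuran
Conditions: BF3·OEt2 (0.2 equiv), CH2Cl2, −30 → 0 °C
Reagents that add atoms: none
Why: Acid-mediated C2 epimerisation of a 2-aryl-2,3-dihydrobenzofuran: the Lewis acid reversibly ionises the C2–O bond to a 4-methoxybenzyl cation, and reclosure should give the more stable trans-2,3-diaryl isomer while C3 stays fixed, with the low temperature and substoichiometric acid chosen to spare the diarylethylene.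

Step 17
Reactants: 10 (2S,3S)-4-(tert-butyldimethylsilyloxy)-6-methoxy-2-[4-(pivaloyloxy)phenyl]-2,3-dihydro-1-benzofuran-3-carboxylic acid; 26 (2R,3R)-6-bromo-3-(3,5-dimethoxyphenyl)-4-methoxy-2-(4-methoxyphenyl)-7-[1-(4-methoxyphenyl)ethenyl]-2,3-dihydro-1-benzofuran
Product: 29 4-{(2S,3S)-4-(tert-butyldimethylsilyloxy)-3-[(2R,3R)-3-(3,5-dimethoxyphenyl)-4-methoxy-2-(4-methoxyphenyl)-7-[1-(4-methoxyphenyl)ethenyl]-2,3-dihydro-1-benzofuran-6-yl]-6-methoxy-2,3-dihydro-1-benzofuran-2-yl}phenyl pivalate, via redox-active ester 27 (not isolated), via arylzinc chloride 28 (not isolated)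
Conditions: 10, N-hydroxyphthalimide, DIC, DMAP (cat.), CH2Cl2, rt; separately 26, Mg, LiCl, ZnCl2, THF, rt; then NiCl2(glyme) (20 mol %), dtbbpy (40 mol %), THF/DMF, rt
Reagents that add atoms: none
Why: Nickel-catalysed decarboxylative Negishi-type arylation of a redox-active ester: single-electron reduction of 27 releases CO2 and the benzylic Ca radical, which is captured by the arylnickel species on the face anti to the Cb aryl group, so reductive elimination should give the trans-2,3-diaryl product.

Step 18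
Reactants: 29 (silyl ether from step 17)
Product: 30 the aryl triflate of 29 (OSO2CF3 in place of OSi(t-Bu)Me2 on ring B)
Conditions: CsF, PhNTf2, DME, rt
Reagents that add atoms: N-phenylbis(trifluoromethanesulfonimide), O=S(=O)(N(c1ccccc1)S(=O)(=O)C(F)(F)F)C(F)(F)F
Why: Fluoride cleaves the aryl silyl ether and the phenoxide is trapped in the same flask by PhNTf2 (one-pot desilylation–triflation), without acid that would ionise the 4-methoxyphenyl dihydrofuran or add to the diarylethylene.

Step 19
Reactants: 30 (aryl triflate)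
Product: 31 the hexa-O-methyl 4'-O-pivaloyl derivative of 33 (seven-membered ring closed; Ca S, Cb S, Ca' R, Cb' R)
Conditions: Pd(OAc)2 (10 mol %), PPh3 (20 mol %), n-Bu4NCl, KOAc, DMF, 90 °C
Reagents that add atoms: none
Why: Intramolecular Mizoroki–Heck reaction in the 7-endo-trig mode: oxidative addition of the aryl triflate to zerovalent palladium, aryl transfer to the unsubstituted CH2 terminus of the 1,1-diarylethylene and β-hydride elimination should give the trisubstituted ring alkene, whereas 6-exo attack would build a quaternary carbon and a neopentyl palladium species without β-hydrogen.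

Step 20
Reactants: 31 (pivalate)
Product: 32 the hexa-O-methyl ether of 33 with a free 4-hydroxyphenyl group on Cb
Conditions: K2CO3, MeOH/THF, rt
Reagents that add atoms: none
Why: Base-catalysed transesterification (methanolysis) removes the aryl pivalate while all other phenols are still methyl ethers.

Step 21
Reactants: 32 (hexamethyl ether)
Product: 33 CNP0325907.1
Conditions: BBr3 (excess), CH2Cl2, −78 °C → rt; then MeOH, H2O
Reagents that add atoms: none
Why: BBr3 demethylation cleaves the six aryl methyl ethers, and any benzylic C–O bond that opens under the Lewis acid should reclose to the trans-dihydrofuran on work-up.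

**Compound list**

1 | (S)-naringenin, (2S)-5,7-dihydroxy-2-(4-hydroxyphenyl)chroman-4-one | O=C1C[C@@H](c2ccc(O)cc2)Oc2cc(O)cc(O)c21 | starting material
2 | (S)-sakuranetin, (2S)-5-hydroxy-2-(4-hydroxyphenyl)-7-methoxychroman-4-one | O=C1C[C@@H](c2ccc(O)cc2)Oc2cc(OC)cc(O)c21 | intermediate
3 | (S)-7-O-methyl-4'-O-pivaloylnaringenin | O=C1C[C@@H](c2ccc(OC(=O)C(C)(C)C)cc2)Oc2cc(OC)cc(O)c21 | intermediate
4 | (S)-5-O-benzyl-7-O-methyl-4'-O-pivaloylnaringenin | O=C1C[C@@H](c2ccc(OC(=O)C(C)(C)C)cc2)Oc2cc(OC)cc(OCc3ccccc3)c21 | intermediate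
5 | 4-[(2S)-5-(benzyloxy)-4,7-dimethoxy-2H-chromen-2-yl]phenyl pivalate (enol ether) | COC1=C[C@@H](c2ccc(OC(=O)C(C)(C)C)cc2)Oc2cc(OC)cc(OCc3ccccc3)c21 | intermediate
6 | methyl (2S,3S)-4-(benzyloxy)-6-methoxy-2-[4-(pivaloyloxy)phenyl]-2,3-dihydro-1-benzofuran-3-carboxylate (trans) | O(Cc1ccccc1)c1cc(OC)cc2c1[C@H](C(=O)OC)[C@@H](c1ccc(OC(=O)C(C)(C)C)cc1)O2 | intermediate
7 | (2S,3S)-4-(benzyloxy)-6-methoxy-2-[4-(pivaloyloxy)phenyl]-2,3-dihydro-1-benzofuran-3-carboxylic acid | O(Cc1ccccc1)c1cc(OC)cc2c1[C@H](C(=O)O)[C@@H](c1ccc(OC(=O)C(C)(C)C)cc1)O2 | intermediate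
8 | (2S,3S)-4-hydroxy-6-methoxy-2-[4-(pivaloyloxy)phenyl]-2,3-dihydro-1-benzofuran-3-carboxylic acid | Oc1cc(OC)cc2c1[C@H](C(=O)O)[C@@H](c1ccc(OC(=O)C(C)(C)C)cc1)O2 | intermediate
9 | tert-butyldimethylsilyl (2S,3S)-4-(tert-butyldimethylsilyloxy)-6-methoxy-2-[4-(pivaloyloxy)phenyl]-2,3-dihydro-1-benzofuran-3-carboxylate | CC(C)(C)[Si](C)(C)Oc1cc(OC)cc2c1[C@H](C(=O)O[Si](C)(C)C(C)(C)C)[C@@H](c1ccc(OC(=O)C(C)(C)C)cc1)O2 | intermediate
10 | (2S,3S)-4-(tert-butyldimethylsilyloxy)-6-methoxy-2-[4-(pivaloyloxy)phenyl]-2,3-dihydro-1-benzofuran-3-carboxylic acid | CC(C)(C)[Si](C)(C)Oc1cc(OC)cc2c1[C@H](C(=O)O)[C@@H](c1ccc(OC(=O)C(C)(C)C)cc1)O2 | intermediate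
11 | 1-bromo-3,5-dimethoxybenzene | COc1cc(Br)cc(OC)c1 | starting material
12 | 4-methoxybenzoyl chloride | COc1ccc(cc1)C(Cl)=O | starting material
13 | (2-bromo-4,6-dimethoxyphenyl)(4-methoxyphenyl)methanone | COc1ccc(cc1)C(=O)c1c(Br)cc(OC)cc1OC | intermediate
14 | (2-bromo-6-hydroxy-4-methoxyphenyl)(4-methoxyphenyl)methanone | COc1ccc(cc1)C(=O)c1c(Br)cc(OC)cc1O | intermediate
15 | rac-3-bromo-2-[1-hydroxy-1-(4-methoxyphenyl)ethyl]-5-methoxyphenol | COc1ccc(cc1)C(C)(O)c1c(Br)cc(OC)cc1O | intermediate
16 | 3-bromo-5-methoxy-2-[1-(4-methoxyphenyl)ethenyl]phenol | COc1ccc(cc1)C(=C)c1c(Br)cc(OC)cc1O | intermediate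
17 | 4-bromo-2-hydroxy-6-methoxy-3-[1-(4-methoxyphenyl)ethenyl]benzaldehyde | COc1ccc(cc1)C(=C)c1c(Br)cc(OC)c(C=O)c1O | intermediate
18 | 4-methoxybenzyl chloride | COc1ccc(CCl)cc1 | starting material
19 | 4-bromo-6-methoxy-2-[(4-methoxybenzyl)oxy]-3-[1-(4-methoxyphenyl)ethenyl]benzaldehyde | COc1ccc(cc1)C(=C)c1c(Br)cc(OC)c(C=O)c1OCc1ccc(OC)cc1 | intermediate
20 | (3,5-dimethoxyphenyl)magnesium bromide | COc1cc([Mg]Br)cc(OC)c1 | starting material
21 | rac-{4-bromo-6-methoxy-2-[(4-methoxybenzyl)oxy]-3-[1-(4-methoxyphenyl)ethenyl]phenyl}(3,5-dimethoxyphenyl)methanol | COc1ccc(cc1)C(=C)c1c(Br)cc(OC)c(C(O)c2cc(OC)cc(OC)c2)c1OCc1ccc(OC)cc1 | intermediate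
22 | {4-bromo-6-methoxy-2-[(4-methoxybenzyl)oxy]-3-[1-(4-methoxyphenyl)ethenyl]phenyl}(3,5-dimethoxyphenyl)methanone | COc1ccc(cc1)C(=C)c1c(Br)cc(OC)c(C(=O)c2cc(OC)cc(OC)c2)c1OCc1ccc(OC)cc1 | intermediate
23 | hydrazone of 22 (E/Z mixture) | COc1ccc(cc1)C(=C)c1c(Br)cc(OC)c(C(=NN)c2cc(OC)cc(OC)c2)c1OCc1ccc(OC)cc1 | intermediate
24 | 5-bromo-2-[diazo(3,5-dimethoxyphenyl)methyl]-1-methoxy-3-[(4-methoxybenzyl)oxy]-4-[1-(4-methoxyphenyl)ethenyl]benzene | COc1ccc(cc1)C(=C)c1c(Br)cc(OC)c(C(=[N+]=[N-])c2cc(OC)cc(OC)c2)c1OCc1ccc(OC)cc1 | intermediate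
25 | (2S,3R)-6-bromo-3-(3,5-dimethoxyphenyl)-4-methoxy-2-(4-methoxyphenyl)-7-[1-(4-methoxyphenyl)ethenyl]-2,3-dihydro-1-benzofuran (cis) | COc1ccc(cc1)[C@H]1Oc2c(C(=C)c3ccc(OC)cc3)c(Br)cc(OC)c2[C@H]1c1cc(OC)cc(OC)c1 | intermediate
26 | (2R,3R)-6-bromo-3-(3,5-dimethoxyphenyl)-4-methoxy-2-(4-methoxyphenyl)-7-[1-(4-methoxyphenyl)ethenyl]-2,3-dihydro-1-benzofuran (trans) | COc1ccc(cc1)[C@@H]1Oc2c(C(=C)c3ccc(OC)cc3)c(Br)cc(OC)c2[C@H]1c1cc(OC)cc(OC)c1 | intermediate
27 | 1,3-dioxoisoindolin-2-yl ester of 10 (redox-active ester) | CC(C)(C)[Si](C)(C)Oc1cc(OC)cc2c1[C@H](C(=O)ON1C(=O)c3ccccc3C1=O)[C@@H](c1ccc(OC(=O)C(C)(C)C)cc1)O2 | intermediate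
28 | arylzinc chloride of 26 (ZnCl in place of Br) | COc1ccc(cc1)[C@@H]1Oc2c(C(=C)c3ccc(OC)cc3)c([Zn]Cl)cc(OC)c2[C@H]1c1cc(OC)cc(OC)c1 | intermediate
29 | 4-{(2S,3S)-4-(tert-butyldimethylsilyloxy)-3-[(2R,3R)-3-(3,5-dimethoxyphenyl)-4-methoxy-2-(4-methoxyphenyl)-7-[1-(4-methoxyphenyl)ethenyl]-2,3-dihydro-1-benzofuran-6-yl]-6-methoxy-2,3-dihydro-1-benzofuran-2-yl}phenyl pivalate | CC(C)(C)[Si](C)(C)Oc1cc(OC)cc2c1[C@H](c1cc(OC)c3c(c1C(=C)c1ccc(OC)cc1)O[C@@H](c1ccc(OC)cc1)[C@@H]3c1cc(OC)cc(OC)c1)[C@@H](c1ccc(OC(=O)C(C)(C)C)cc1)O2 | intermediate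
30 | aryl triflate of 29 (4-trifluoromethanesulfonyloxy on ring B, otherwise as 29) | O=S(=O)(Oc1cc(OC)cc2c1[C@H](c1cc(OC)c3c(c1C(=C)c1ccc(OC)cc1)O[C@@H](c1ccc(OC)cc1)[C@@H]3c1cc(OC)cc(OC)c1)[C@@H](c1ccc(OC(=O)C(C)(C)C)cc1)O2)C(F)(F)F | intermediate
31 | hexa-O-methyl 4'-O-pivaloyl derivative of 33: OMe on ring B, ring C, the alkene aryl, the Cb' aryl and both positions of the 3,5-disubstituted phenyl; OPiv on the Cb aryl; Ca S, Cb S, Ca' R, Cb' R | COc1ccc(C2=Cc3cc(OC)cc4c3[C@H](c3cc(OC)c5c(c32)O[C@@H](c2ccc(OC)cc2)[C@@H]5c2cc(OC)cc(OC)c2)[C@@H](c2ccc(OC(=O)C(C)(C)C)cc2)O4)cc1 | intermediate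
32 | hexa-O-methyl ether of 33 with free 4-hydroxyphenyl on Cb; Ca S, Cb S, Ca' R, Cb' R | COc1ccc(C2=Cc3cc(OC)cc4c3[C@H](c3cc(OC)c5c(c32)O[C@@H](c2ccc(OC)cc2)[C@@H]5c2cc(OC)cc(OC)c2)[C@@H](c2ccc(O)cc2)O4)cc1 | intermediate
33 | CNP0325907.1; Ca S, Cb S, Ca' R, Cb' R | Oc1ccc(C2=Cc3cc(O)cc4c3[C@H](c3cc(O)c5c(c32)O[C@@H](c2ccc(O)cc2)[C@@H]5c2cc(O)cc(O)c2)[C@@H](c2ccc(O)cc2)O4)cc1 | target

**Step count and risks**

Total step count: 21. Longest linear sequence: 14 steps (steps 8–16, then 17–21); the naringenin branch has 7 steps before the union.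

Steps most likely to fail:

1. Step 17 (decarboxylative arylation). The Ca radical is flanked by the silyloxy-bearing ring B and by Cb, and the aryl partner carries the 1-arylvinyl group ortho to the metal. Capture of the radical by the arylnickel species may therefore be slower than radical dimerisation or reduction, and magnesium insertion and zinc-to-nickel transfer at the hindered position may be sluggish. Fallback: from acid 10 and bromide 26 directly to 29 by metallaphotoredox decarboxylative arylation (Ir[dF(CF3)ppy]2(dtbbpy)PF6, NiCl2(glyme), dtbbpy, Cs2CO3, DMF, blue light, rt). The carboxylate of 10 is oxidised to the same Ca radical, while 26 enters by oxidative addition of its C–Br bond to nickel, so neither the redox-active ester nor the hindered organozinc has to be made. No new compound arises on this path (F0).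

2. Step 19 (7-endo Heck closure). Aryl transfer may go to the internal alkene carbon (6-exo), or slow rotation about the Ca–ring C bond may keep the alkene away from the arylpalladium species, so that reduction of the triflate takes over. Fallback: from triflate 30, palladium-catalysed reductive carbonylation (Pd(OAc)2, dppp, CO, Et3SiH, Na2CO3, DMF, 70 °C) would give the ring-B aldehyde F1. Oxidative cleavage of its 1,1-diarylethylene (OsO4 cat., NaIO4, 2,6-lutidine, dioxane/H2O) would give the keto aldehyde F2. Intramolecular McMurry coupling (TiCl4, Zn, pyridine, THF, reflux) joins the two carbonyl carbons and returns to 31.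

3. Step 15 (carbene C–H insertion). The doubly ortho-substituted diaryl carbene may show poor facial selectivity, insert into the neighbouring methoxy C–H bond, or form azine, and the preceding hydrazone condensation may stall. Fallback: from aldehyde 17, addition of 20 (2.2 equiv, THF, 0 °C) would give the ortho-hydroxybenzhydrol F3, and p-toluenesulfinic acid (CH2Cl2, rt) would convert it into the benzylic sulfone F4. Treatment of F4 with the (4-methoxybenzyl)sulfonium salt of isothiocineole and Cs2CO3 (CH2Cl2, 0 °C) generates an ortho-quinone methide and the chiral benzyl ylide. Their [4+1] annulation (conjugate addition, then displacement of the sulfide by the phenoxide) should close the trans-dihydrofuran and return to 26 without passing through 19–25.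

**Further compounds**

F0 | step 17 | none | none
F1 | step 19 | 4-{(2S,3S)-3-[(2R,3R)-3-(3,5-dimethoxyphenyl)-4-methoxy-2-(4-methoxyphenyl)-7-[1-(4-methoxyphenyl)ethenyl]-2,3-dihydro-1-benzofuran-6-yl]-4-formyl-6-methoxy-2,3-dihydro-1-benzofuran-2-yl}phenyl pivalate | O=Cc1cc(OC)cc2c1[C@H](c1cc(OC)c3c(c1C(=C)c1ccc(OC)cc1)O[C@@H](c1ccc(OC)cc1)[C@@H]3c1cc(OC)cc(OC)c1)[C@@H](c1ccc(OC(=O)C(C)(C)C)cc1)O2
F2 | step 19 | keto aldehyde: as F1 with a 4-methoxybenzoyl group in place of the 1-(4-methoxyphenyl)ethenyl group | O=Cc1cc(OC)cc2c1[C@H](c1cc(OC)c3c(c1C(=O)c1ccc(OC)cc1)O[C@@H](c1ccc(OC)cc1)[C@@H]3c1cc(OC)cc(OC)c1)[C@@H](c1ccc(OC(=O)C(C)(C)C)cc1)O2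
F3 | step 15 | rac-3-bromo-6-[(3,5-dimethoxyphenyl)(hydroxy)methyl]-5-methoxy-2-[1-(4-methoxyphenyl)ethenyl]phenol | COc1ccc(cc1)C(=C)c1c(Br)cc(OC)c(C(O)c2cc(OC)cc(OC)c2)c1O
F4 | step 15 | rac-3-bromo-6-[(3,5-dimethoxyphenyl)(4-methylbenzenesulfonyl)methyl]-5-methoxy-2-[1-(4-methoxyphenyl)ethenyl]phenol | COc1ccc(cc1)C(=C)c1c(Br)cc(OC)c(C(c2cc(OC)cc(OC)c2)S(=O)(=O)c2ccc(C)cc2)c1O
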